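**Retrosynthetic overview**

- The C3 angelate and the primary allylic acetate are installed last on a cis-3-hydroxy-2-(3-hydroxyprop-1-en-2-yl)-2,3-dihydrobenzofuran core.
- The strategy rests on ring A (C3a, C4, C5, C6, C7, C7a): oxygens on C6 and C7a, the acetyl group on C5 and hydrogens on C4 and C7, which is the pattern a 1,1,3-trioxygenated diene and an alkynyl methyl ketone deliver.
- Key disconnection: C3a–C4 and C5–C6 (Diels–Alder addition, then aromatisation) give a 5-[2,2-bis(silyloxy)vinyl]-2,3-dihydrofuran and but-3-yn-2-one.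
- The diene comes from an (E)-ylidene acetic acid, made from a γ-lactone by acetate enolate addition and cyclodehydration; the lactone comes from 2-deoxy-D-glucose, whose C3 and C4 become C3 and C2 of the target.
- Ring order: the oxygen heterocycle first (sugar γ-lactone, then 2-ylidene tetrahydrofuran, then 2,3-dihydrofuran), ring A last.

Key step: step 12

Remark: O1, C2, C3, C3a, C4–C7 and C7a denote the benzofuran positions of the target throughout; "sugar C1–C6" denotes the carbons of 2-deoxy-D-glucose.

**Route**

Step 1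
Reactants: 1 2-deoxy-D-glucose
Product: 3 2-deoxy-D-arabino-hexono-1,4-lactone, via 2-deoxy-D-gluconic acid 2 (not isolated)
Conditions: Br2, H2O, rt; then Amberlite IRA-67 (free base), evaporation at 50 °C
Reagents that add atoms: none
Why: Bromine-water oxidation of the aldose to the aldonic acid followed by γ-lactonisation on concentration is the standard entry to aldono-1,4-lactones and touches no stereocentre, so sugar C3 and C4 (future C3 and C2) are carried over unchanged.

Step 2
Reactants: 3 2-deoxy-D-arabino-hexono-1,4-lactone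
Product: 4 2-deoxy-5,6-O-isopropylidene-D-arabino-hexono-1,4-lactone
Conditions: Me2C(OMe)2, TsOH·H2O (cat.), acetone, rt
Reagents that add atoms: 2,2-dimethoxypropane, COC(C)(C)OC
Why: Acid-catalysed transacetalisation should place the isopropylidene group on the terminal 5,6-diol (dioxolane favoured over the 3,5-dioxane), leaving only O3 free.

Step 3
Reactants: 4 2-deoxy-5,6-O-isopropylidene-D-arabino-hexono-1,4-lactone
Product: 5 3-O-TBS-5,6-O-isopropylidene lactone
Conditions: TBSCl, imidazole, DMF, rt
Reagents that add atoms: tert-butyldimethylsilyl chloride, CC(C)(C)[Si](C)(C)Cl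
Why: Imidazole-promoted silylation of the single free secondary alcohol (silyl ether formation) is mild enough for the β-hydroxy lactone.

Step 4
Reactants: 5 3-O-TBS-5,6-O-isopropylidene lactone
Product: 6 3-O-TBS lactone 5,6-diol
Conditions: AcOH/H2O 4:1, 40 °C
Reagents that add atoms: none
Why: Mild aqueous-acid acetal hydrolysis cleaves the terminal acetonide faster than the secondary silyl ether.

Step 5
Reactants: 6 3-O-TBS lactone 5,6-diol
Product: 7 3,6-bis-O-TBS lactone with free 5-OH
Conditions: TBSCl (1.05 equiv), imidazole, CH2Cl2, −20 → 0 °C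
Reagents that add atoms: tert-butyldimethylsilyl chloride, CC(C)(C)[Si](C)(C)Cl
Why: Kinetically controlled silylation distinguishes the primary C6 hydroxyl from the hindered secondary C5 hydroxyl.

Step 6
Reactants: 7 3,6-bis-O-TBS lactone with free 5-OH
Product: 8 5-keto lactone
Conditions: Dess–Martin periodinane, pyridine, CH2Cl2, 0 °C → rt
Reagents that add atoms: none
Why: Dess–Martin oxidation of the only free alcohol runs under buffered, non-enolising conditions, so the adjacent oxygen-bearing centre (sugar C4) should not epimerise.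

Step 7
Reactants: 8 5-keto lactone
Product: 9 5-methylene lactone
Conditions: Zn, CH2Br2, TiCl4, THF/CH2Cl2, 0 °C → rt
Reagents that add atoms: dibromomethane, BrCBr
Why: Takai–Lombardo methylenation uses a non-basic titanium–zinc methylene reagent that is selective for the ketone over the lactone, so neither epimerisation at sugar C4 nor β-elimination of the C3 silyloxy group is expected.

Step 8
Reactants: 9 5-methylene lactone; 10 allyl acetate
Product: 12 allyl δ-hydroxy-β-keto ester (ring–chain tautomers), via lithium enolate of allyl acetate 11 (not isolated)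
Conditions: 10, LiN(SiMe3)2, THF, −78 °C; then 9, −78 °C; AcOH quench
Reagents that add atoms: none
Why: Claisen-type addition of the ester enolate to the lactone carbonyl at low temperature stops at the β-keto ester stage (protected as its enolate) and does not involve the two stereocentres.

Step 9
Reactants: 12 allyl δ-hydroxy-β-keto ester
Product: 13 allyl (E)-ylidene acetate
Conditions: (CO2H)2 (anhydrous, cat.), MgSO4, CH2Cl2, rt
Reagents that add atoms: none
Why: Acid-catalysed cyclodehydration (5-exo attack of the hydroxyl on the ketone, then loss of water towards the ester) gives the conjugated exocyclic enol ether, whose E geometry (ester anti to the ring oxygen) is the thermodynamic one and places the ring CH2 syn to the carbonyl.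

Step 10
Reactants: 13 allyl (E)-ylidene acetate
Product: 14 (E)-ylidene acetic acid
Conditions: Pd(PPh3)4 (cat.), morpholine, THF, rt; pH 5 buffer work-up
Reagents that add atoms: none
Why: Tsuji–Trost deallylation with zerovalent palladium and an amine allyl scavenger frees the acid under neutral conditions that the enol ether and both silyl ethers tolerate.

Step 11
Reactants: 14 (E)-ylidene acetic acid
Product: 16 bis(trimethylsilyl) vinylketene acetal diene, via trimethylsilyl ester 15 (not isolated)
Conditions: HN(SiMe3)2, Me3SiCl (cat.), THF, 40 °C, evaporate; Me3SiCl, THF, −78 °C, then LiN(iPr)2 added last; pentane, filtration under Ar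
Reagents that add atoms: hexamethyldisilazane, C[Si](C)(C)N[Si](C)(C)C; chlorotrimethylsilane, C[Si](C)(C)Cl
Why: Kinetic γ-deprotonation of the β-alkoxy enoate silyl ester by the amide base with internal silyl chloride quench (O-silylation of the dienolate) gives the bis(silyl) ketene acetal, and trapping at −78 °C is meant to outrun β-elimination of the C3 silyloxide.

Step 12
Reactants: 16 bis(trimethylsilyl) vinylketene acetal diene; 17 but-3-yn-2-one
Product: 19 5-acetyl-6-(trimethylsilyloxy)-2,3-dihydrobenzofuran bis-TBS ether, via cycloadduct 18 (not isolated)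
Conditions: 17 (2 equiv), 2,6-di-tert-butylpyridine (0.1 equiv), toluene, 0 °C → rt
Reagents that add atoms: none
Why: The electron-rich diene C6=C7–C7a=C3a (donor oxygens on C6 and C7a) attacks the unsubstituted alkyne carbon of 17 through C3a in a Michael-like, asynchronous [4+2] cycloaddition, and the resulting allenolate carbon (future C5) closes onto the silyloxy-stabilised C6, so C3a–C4 and C5–C6 form and ring A closes as a six-membered carbocycle in one operation. The closest known reaction type is the thermal Diels–Alder addition and aromatisation of 1,1,3-trioxygenated vinylketene acetals with alkynones to give 2,4-dioxygenated aryl ketones. In cycloadduct 18 the C6 silyl ketal and the doubly activated C3a–H are 1,4-related, so loss of Me3SiOH aromatises ring A and leaves the C6 oxygen as its silyl ether. The only new stereocentre, C3a in 18, is transient and erased on aromatisation, while C2 and C3 are spectators whose bonds are not involved. Regioselectivity (acetyl on C5, next to the C6 oxygen) follows from diene polarisation: the largest HOMO coefficient lies on C3a and the largest LUMO coefficient of the ynone on its terminal carbon. The step also needs loss of the C6 silanol to outrun loss of the allylic C3 silanol (furan formation), which the much easier ionisation of the ketal carbon and base-buffered, Lewis-acid-free conditions at or below room temperature should secure.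

Step 13
Reactants: 19 5-acetyl-6-(trimethylsilyloxy)-2,3-dihydrobenzofuran bis-TBS ether (crude)
Product: 20 phenol primary alcohol with C3–OTBS
Conditions: HF·pyridine, pyridine, THF, 0 °C
Reagents that add atoms: none
Why: Buffered fluoride cleaves the labile aryl trimethylsilyl ether and the primary allylic silyl ether much faster than the hindered secondary benzylic one (selective desilylation).

Step 14
Reactants: 20 phenol primary alcohol with C3–OTBS
Product: 21 aryl acetate primary acetate with C3–OTBS
Conditions: Ac2O, Et3N, DMAP (cat.), CH2Cl2, 0 °C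
Reagents that add atoms: acetic anhydride, CC(=O)OC(C)=O
Why: Nucleophile-catalysed acylation installs the required primary allylic acetate and at the same time masks the phenol as an aryl acetate for the later esterification.

Step 15
Reactants: 21 aryl acetate primary acetate with C3–OTBS
Product: 22 C3 alcohol diacetate
Conditions: HF·pyridine, THF, 0 °C → rt
Reagents that add atoms: none
Why: Longer exposure to HF·pyridine removes the remaining secondary silyl ether (desilylation) while both esters are inert, and C3 keeps its configuration because its C–O bond is not broken.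

Step 16
Reactants: 22 C3 alcohol diacetate; 23 angelic acid
Product: 25 C3 angelate diacetate, via mixed anhydride 24 (not isolated)
Conditions: 23, 2,4,6-Cl3C6H2COCl, Et3N, toluene, rt; then 22, 75 °C
Reagents that add atoms: none
Why: Acylation by the preformed mixed anhydride (Yamaguchi-type esterification run without a nucleophilic catalyst) should transfer the angeloyl group with retention at C3 and without Z to E isomerisation.

Step 17
Reactants: 25 C3 angelate diacetate
Product: 26 target CNP0323250.1
Conditions: NH4OAc, MeOH/H2O 4:1, rt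
Reagents that add atoms: none
Why: The aryl ester is far more electrophilic than the two alkyl esters, so near-neutral ammonium acetate-mediated methanolysis (chemoselective transesterification) should remove only the phenolic acetate and avoid phenoxide-driven loss of the C3 ester.

**Compound list**

1 | 2-deoxy-D-glucose (2-deoxy-D-arabino-hexose) | O=CC[C@@H](O)[C@H](O)[C@H](O)CO | starting material
2 | 2-deoxy-D-gluconic acid, (3R,4S,5R)-3,4,5,6-tetrahydroxyhexanoic acid | OC(=O)C[C@@H](O)[C@H](O)[C@H](O)CO | intermediate
3 | 2-deoxy-D-arabino-hexono-1,4-lactone, (4R,5S)-5-[(1R)-1,2-dihydroxyethyl]-4-hydroxyoxolan-2-one | O=C1C[C@@H](O)[C@@H]([C@H](O)CO)O1 | intermediate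
4 | 2-deoxy-5,6-O-isopropylidene-D-arabino-hexono-1,4-lactone | O=C1C[C@@H](O)[C@@H]([C@H]2COC(C)(C)O2)O1 | intermediate
5 | 3-O-(tert-butyldimethylsilyl)-2-deoxy-5,6-O-isopropylidene-D-arabino-hexono-1,4-lactone | O=C1C[C@@H](O[Si](C)(C)C(C)(C)C)[C@@H]([C@H]2COC(C)(C)O2)O1 | intermediate
6 | 3-O-(tert-butyldimethylsilyl)-2-deoxy-D-arabino-hexono-1,4-lactone | O=C1C[C@@H](O[Si](C)(C)C(C)(C)C)[C@@H]([C@H](O)CO)O1 | intermediate
7 | 3,6-bis-O-(tert-butyldimethylsilyl)-2-deoxy-D-arabino-hexono-1,4-lactone | O=C1C[C@@H](O[Si](C)(C)C(C)(C)C)[C@@H]([C@H](O)CO[Si](C)(C)C(C)(C)C)O1 | intermediate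
8 | (4R,5S)-4-[(tert-butyldimethylsilyl)oxy]-5-{[(tert-butyldimethylsilyl)oxy]acetyl}oxolan-2-one | O=C1C[C@@H](O[Si](C)(C)C(C)(C)C)[C@@H](C(=O)CO[Si](C)(C)C(C)(C)C)O1 | intermediate
9 | (4R,5R)-4-[(tert-butyldimethylsilyl)oxy]-5-{3-[(tert-butyldimethylsilyl)oxy]prop-1-en-2-yl}oxolan-2-one | O=C1C[C@@H](O[Si](C)(C)C(C)(C)C)[C@@H](C(=C)CO[Si](C)(C)C(C)(C)C)O1 | intermediate
10 | allyl acetate (prop-2-en-1-yl acetate) | CC(=O)OCC=C | starting material
11 | lithium enolate of allyl acetate, lithium 1-(prop-2-en-1-yloxy)ethen-1-olate | [Li+].[O-]C(=C)OCC=C | intermediate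
12 | prop-2-en-1-yl (5R,6R)-5,8-bis[(tert-butyldimethylsilyl)oxy]-6-hydroxy-7-methylidene-3-oxooctanoate (open-chain form drawn; in equilibrium with its cyclic hemiketals) | C=CCOC(=O)CC(=O)C[C@@H](O[Si](C)(C)C(C)(C)C)[C@H](O)C(=C)CO[Si](C)(C)C(C)(C)C | intermediate
13 | prop-2-en-1-yl (2E)-2-[(4R,5R)-4-[(tert-butyldimethylsilyl)oxy]-5-{3-[(tert-butyldimethylsilyl)oxy]prop-1-en-2-yl}oxolan-2-ylidene]acetate | C=CCOC(=O)/C=C1\C[C@@H](O[Si](C)(C)C(C)(C)C)[C@@H](C(=C)CO[Si](C)(C)C(C)(C)C)O1 | intermediate
14 | (2E)-2-[(4R,5R)-4-[(tert-butyldimethylsilyl)oxy]-5-{3-[(tert-butyldimethylsilyl)oxy]prop-1-en-2-yl}oxolan-2-ylidene]acetic acid | OC(=O)/C=C1\C[C@@H](O[Si](C)(C)C(C)(C)C)[C@@H](C(=C)CO[Si](C)(C)C(C)(C)C)O1 | intermediate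
15 | trimethylsilyl (2E)-2-[(4R,5R)-4-[(tert-butyldimethylsilyl)oxy]-5-{3-[(tert-butyldimethylsilyl)oxy]prop-1-en-2-yl}oxolan-2-ylidene]acetate | C[Si](C)(C)OC(=O)/C=C1\C[C@@H](O[Si](C)(C)C(C)(C)C)[C@@H](C(=C)CO[Si](C)(C)C(C)(C)C)O1 | intermediate
16 | (2R,3R)-5-[2,2-bis(trimethylsilyloxy)ethenyl]-3-[(tert-butyldimethylsilyl)oxy]-2-{3-[(tert-butyldimethylsilyl)oxy]prop-1-en-2-yl}-2,3-dihydrofuran (cis) | C=C(CO[Si](C)(C)C(C)(C)C)[C@H]1OC(C=C(O[Si](C)(C)C)O[Si](C)(C)C)=C[C@H]1O[Si](C)(C)C(C)(C)C | intermediate
17 | but-3-yn-2-one | CC(=O)C#C | starting material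
18 | 1-[(2R,3R)-3-[(tert-butyldimethylsilyl)oxy]-2-{3-[(tert-butyldimethylsilyl)oxy]prop-1-en-2-yl}-6,6-bis(trimethylsilyloxy)-2,3,3a,6-tetrahydro-1-benzofuran-5-yl]ethanone (C3a epimers) | C=C(CO[Si](C)(C)C(C)(C)C)[C@H]1OC2=CC(O[Si](C)(C)C)(O[Si](C)(C)C)C(C(C)=O)=CC2[C@H]1O[Si](C)(C)C(C)(C)C | intermediate
19 | 1-[(2R,3R)-3-[(tert-butyldimethylsilyl)oxy]-2-{3-[(tert-butyldimethylsilyl)oxy]prop-1-en-2-yl}-6-(trimethylsilyloxy)-2,3-dihydro-1-benzofuran-5-yl]ethanone | C=C(CO[Si](C)(C)C(C)(C)C)[C@H]1Oc2cc(O[Si](C)(C)C)c(C(C)=O)cc2[C@H]1O[Si](C)(C)C(C)(C)C | intermediate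
20 | 1-[(2R,3R)-3-[(tert-butyldimethylsilyl)oxy]-6-hydroxy-2-(3-hydroxyprop-1-en-2-yl)-2,3-dihydro-1-benzofuran-5-yl]ethanone | C=C(CO)[C@H]1Oc2cc(O)c(C(C)=O)cc2[C@H]1O[Si](C)(C)C(C)(C)C | intermediate
21 | 2-[(2R,3R)-6-acetoxy-5-acetyl-3-[(tert-butyldimethylsilyl)oxy]-2,3-dihydro-1-benzofuran-2-yl]prop-2-en-1-yl acetate | C=C(COC(C)=O)[C@H]1Oc2cc(OC(C)=O)c(C(C)=O)cc2[C@H]1O[Si](C)(C)C(C)(C)C | intermediate
22 | 2-[(2R,3R)-6-acetoxy-5-acetyl-3-hydroxy-2,3-dihydro-1-benzofuran-2-yl]prop-2-en-1-yl acetate | C=C(COC(C)=O)[C@H]1Oc2cc(OC(C)=O)c(C(C)=O)cc2[C@H]1O | intermediate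
23 | angelic acid, (2Z)-2-methylbut-2-enoic acid | C/C=C(/C)C(=O)O | starting material
24 | (2Z)-2-methylbut-2-enoic 2,4,6-trichlorobenzoic anhydride | C/C=C(/C)C(=O)OC(=O)c1c(Cl)cc(Cl)cc1Cl | intermediate
25 | (2R,3R)-6-acetoxy-5-acetyl-2-[3-(acetyloxy)prop-1-en-2-yl]-2,3-dihydro-1-benzofuran-3-yl (2Z)-2-methylbut-2-enoate | C=C(COC(C)=O)[C@H]1Oc2cc(OC(C)=O)c(C(C)=O)cc2[C@H]1OC(=O)/C(C)=C\C | intermediate
26 | (2R,3R)-5-acetyl-2-[3-(acetyloxy)prop-1-en-2-yl]-6-hydroxy-2,3-dihydro-1-benzofuran-3-yl (2Z)-2-methylbut-2-enoate (CNP0323250.1) | C=C(COC(C)=O)[C@H]1Oc2cc(O)c(C(C)=O)cc2[C@H]1OC(=O)/C(C)=C\C | target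

**Step count**

Total steps: 17. Longest linear sequence: 17 steps (1 to 26); compounds 10, 17 and 23 are purchased.

**Steps most likely to fail**

Step 12 (key step). The allylic C3 silanol may be lost from diene 16, aromatising the five-membered ring to a furan, faster than the cycloaddition proceeds. The alkynone may also oligomerise under the influence of the released silanol, or the addition may stop after the first C–C bond without closure of ring A. The fallback builds ring A without the vinylketene acetal and without the alkynone. It sets out from acid 14, which is activated with carbonyldiimidazole to acyl imidazolide F1. F1 acylates the lithium enolate of acetone (two equivalents, THF, −78 °C; Claisen condensation forming C5–C6) to give β-diketone F2. Condensation with N,N-dimethylformamide dimethyl acetal at the central methylene supplies C4 as dimethylaminomethylene diketone F3. Warming F3 in toluene with catalytic pyridinium acetate should let the vinylogous enol terminus C3a add to the aminomethylene carbon (six-membered closure forming C3a–C4); loss of dimethylamine and tautomerisation would give phenol F4, which carries both tert-butyldimethylsilyl ethers. F4 is desilylated at the primary oxygen under the conditions of step 13 and so comes back to the route at 20.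

Step 11. The C3 silyloxide may undergo β-elimination from the lithium dienolate (irreversible furan formation), or vinylic α-deprotonation and C-silylation may compete with γ-enolisation. The fallback replaces deprotonation by a strong base with electrophile-first (soft) enolisation. It sets out from silyl ester 15, which is treated with Me3SiOTf and Et3N in Et2O at 0 °C. The carbonyl oxygen is silylated first and the amine then removes the γ-proton from the resulting oxocarbenium ion, the manifold by which butenolides are turned into 2-silyloxyfurans, so no anionic dienolate with a β-leaving group is formed. The fallback returns to the route at 16 and makes no new compound (F0).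

Step 16. The angeloyl unit may isomerise from Z to E (tiglate) during activation or acyl transfer, and slow acylation of the hindered cis C3 alcohol leaves time for ionisation at the benzylic carbon. The fallback builds the Z-enoate on the ester after acylation. It sets out from alcohol 22, which is esterified with 2-[bis(2,2,2-trifluoroethoxy)phosphoryl]propanoic acid (DCC, DMAP cat., CH2Cl2, 0 °C) to give phosphonate F5. Still–Gennari olefination of F5 with acetaldehyde (KN(SiMe3)2, 18-crown-6, THF, −78 °C) should form the Z-trisubstituted alkene and return to the route at 25.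

**Further compounds**

F1 | step 12 | 1-{(2E)-2-[(4R,5R)-4-[(tert-butyldimethylsilyl)oxy]-5-{3-[(tert-butyldimethylsilyl)oxy]prop-1-en-2-yl}oxolan-2-ylidene]acetyl}imidazole | O=C(/C=C1\C[C@@H](O[Si](C)(C)C(C)(C)C)[C@@H](C(=C)CO[Si](C)(C)C(C)(C)C)O1)n1ccnc1
F2 | step 12 | (1E)-1-[(4R,5R)-4-[(tert-butyldimethylsilyl)oxy]-5-{3-[(tert-butyldimethylsilyl)oxy]prop-1-en-2-yl}oxolan-2-ylidene]pentane-2,4-dione | CC(=O)CC(=O)/C=C1\C[C@@H](O[Si](C)(C)C(C)(C)C)[C@@H](C(=C)CO[Si](C)(C)C(C)(C)C)O1
F3 | step 12 | (1E)-1-[(4R,5R)-4-[(tert-butyldimethylsilyl)oxy]-5-{3-[(tert-butyldimethylsilyl)oxy]prop-1-en-2-yl}oxolan-2-ylidene]-3-[(dimethylamino)methylidene]pentane-2,4-dione | CN(C)C=C(C(C)=O)C(=O)/C=C1\C[C@@H](O[Si](C)(C)C(C)(C)C)[C@@H](C(=C)CO[Si](C)(C)C(C)(C)C)O1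
F4 | step 12 | 1-[(2R,3R)-3-[(tert-butyldimethylsilyl)oxy]-2-{3-[(tert-butyldimethylsilyl)oxy]prop-1-en-2-yl}-6-hydroxy-2,3-dihydro-1-benzofuran-5-yl]ethanone | C=C(CO[Si](C)(C)C(C)(C)C)[C@H]1Oc2cc(O)c(C(C)=O)cc2[C@H]1O[Si](C)(C)C(C)(C)C
F0 | step 11 | none | none
F5 | step 16 | (2R,3R)-6-acetoxy-5-acetyl-2-[3-(acetyloxy)prop-1-en-2-yl]-2,3-dihydro-1-benzofuran-3-yl 2-[bis(2,2,2-trifluoroethoxy)phosphoryl]propanoate | C=C(COC(C)=O)[C@H]1Oc2cc(OC(C)=O)c(C(C)=O)cc2[C@H]1OC(=O)C(C)P(=O)(OCC(F)(F)F)OCC(F)(F)F
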